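If two nucleophiles compete for one short-lived intermediate, I start from the even split and measure away from it, and these flasks are a good place to try that.

    second nucleophile + target → over-reaction product (k1 = 0.024 M⁻¹ s⁻¹, Ea1 = 80.0 kJ mol⁻¹)
    2 substrate → self-condensation product (k2 = 3.9 × 10⁻⁵ M⁻¹ s⁻¹, Ea2 = 93.0 kJ mol⁻¹)
    second nucleophile + intermediate → other capture product (k3 = 43 M⁻¹ s⁻¹, Ea3 = 51.0 kJ mol⁻¹)
    intermediate → solvolysis product (k4 = 0.099 s⁻¹, Ea4 = 95.0 kJ mol⁻¹)
    substrate → intermediate (k5 = 0.0011 s⁻¹, Ea5 = 102 kJ mol⁻¹)
    first nucleophile + intermediate → target (k6 = 97 M⁻¹ s⁻¹, Ea6 = 57.0 kJ mol⁻¹)
    (constants at 70 °C)

all flasks: substrate 15 mM; first nucleophile 16.5 mM; second nucleophile 14.2 mM; time 1.0 h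

| flask | temperature |
|---|---|
| north | 25 °C |
| south-west | 55 °C |
| east | 40 °C |
| north-west | 70 °C |

- percent here means substrate units held: one self-condensation product counts as two
- two of one species on the left: rate k times its square, two consumed each time
- the list of constants is for 70 °C, to be carried to other temperatures by the activation energies

1. the best flask by amount of target, in percent of the substrate charged; "all alike" if 1.5 percentage points covers them all (north / south-west / east / north-west / all alike)
2. amount of target at the end, in percent of the substrate charged, north
3. amount of target at the end, in percent of the substrate charged, south-west
4. amount of target at the end, in percent of the substrate charged, east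
5. amount of target at the end, in percent of the substrate charged, north-west

What becomes of the intermediate in north-west? At 70 °C and the charged amounts, the first nucleophile takes it at 1.60 s⁻¹, the second nucleophile at 0.611 s⁻¹ and solvolysis at 0.099 s⁻¹, while substrate feeds it at 0.0011 s⁻¹, so the feed is the rate-limiting step, slower than each way out, and I expect the intermediate to leave about as fast as it is made.

What number would you carry from this? The capture odds, the rate at which the first nucleophile takes the intermediate over the rate at which the second takes it, at the charged amounts, whose zero of the scale is even odds of 1, and north-west stands at 2.62; with solvolysis counted in, that makes a share of 69.3% for the first nucleophile.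

And the yield of target in north-west? For 1.0 h I reckon a conversion of substrate of 98.1%, and I drop self-condensation, since at the start of north-west substrate goes to intermediate 940 times as fast as it goes to self-condensation product, so I reckon capture by the first nucleophile at 68.0% of the substrate, counting target and whatever has gone on to over-reaction product.

Where is that weak? Target does not stay, for with the second nucleophile at its charge the loss is pseudo-first-order at 3.408 × 10⁻⁴ s⁻¹, about a third of the feed, and the series formula then leaves 27.5%; but the second nucleophile falls as capture and over-reaction consume it, so that figure takes the loss too fast, and I commit to target in north-west between 27.5% and 68.0%.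

Why not the cold end? Over the span from north to north-west over-reaction speeds up by a factor of 69, and the feed, with its higher activation energy, by a factor of 220, so I reckon a conversion of 1.78% in north, less than my lower mark, and I rank north-west above north; south-west and east I leave unreckoned.

The forecast goes further, naming north-west as best, with 1.15% in north, 7.8% in east, 30.4% in south-west and 37.5% in north-west, the last within 33% to 42%, a narrower range than mine, and it says that “the short-lived intermediate goes about two-thirds to target”.

The flask gives north-west as best, with 1.15% in north, 7.77% in east, 30.7% in south-west and 37.6% in north-west. At 1.00 h north-west holds 37.6% target, 26.5% over-reaction product and 28.0% other capture product, so target and over-reaction product together stand to other capture product at 2.29, a ratio gathered over the whole hour and not the odds at the charged amounts. The neighbour of north-west charged with 8.5 mM of second nucleophile has capture odds at its charged amounts of 4.38, higher than the 2.62 of north-west, its ratio over the hour is 3.75, higher than the 2.29 of north-west, and it ends with 53.6% target.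

The constants belong to no real substance.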